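Slowness did not look like the issue: in the south-west run the starting material stood near 0.400 of its charge from 0.500 d to 6.00 d. So I took the coupling partner, the limiting reagent there, as consumed by the first reading, and expected the flask at 5.0 d to end by its charge, not by time.

| flask | starting material | coupling partner | remark | time |
|---|---|---|---|---|
| south-west | 0.20 M | 0.12 M | run made earlier |  |
| north | 0.20 M | 0.48 M | run made earlier |  |
| flask | 0.20 M | 0.240 M |  | 5.0 d |

| run | time / d | starting material / % | mono adduct / % | other mono adduct / % |
|---|---|---|---|---|
| south-west | 0.500 | 38 | 16 | 22 |
| south-west | 1.04 | 40 | 18 | 22 |
| south-west | 2.50 | 42 | 22 | 21 |
| south-west | 6.00 | 40 | 20 | 21 |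
| north | 1.67 | 1 | 2 | 1 |
| north | 3.00 | 0 | 0 | 0 |
| north | 5.00 | 1 | 1 | 0 |
| north | 6.00 | 1 | 0 | 1 |

(scatter of a reading: 1.5 percentage points)

- steps under discussion: starting material + coupling partner -> mono adduct; starting material <-> dormant form; starting material + coupling partner -> other mono adduct; coupling partner + other mono adduct -> bis adduct; coupling partner + mono adduct -> bis adduct

- amount of starting material at 5.0 d, in percent of the starting material charged
- amount of mono adduct at 5.0 d, in percent of the starting material charged
- amount of other mono adduct at 5.0 d, in percent of the starting material charged
- amount of bis adduct at 5.0 d, in percent of the starting material charged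

Starting material takes up partner to give either mono adduct, either adduct takes a second partner to give bis adduct, and starting material exchanges with dormant form. I treated the two mono adducts as one pool.

In the south-west run, 0.600 of partner was charged per starting material, and the mono adducts read 0.405. Taking the partner as spent, the partner balance gave bis adduct 0.0975, and closing the total left a pool of starting material and dormant form together of 0.497. From that pool, my reckoning gave mono adducts of 0.503 with no second addition and 0.347 with a second addition as fast as the first. Going round once more with the second addition at 0.5 of the rate of the first gave 0.416, close to the reading.

That rate yields my rule, the survivor fraction: the share of the charge never touched by partner, starting material and dormant form together. With the partner spent and that relative rate held, divide the partner charged per starting material by two, subtract from one, and square. For the flask this gave 0.160, with mono adducts 0.480 and bis adduct 0.360.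

The weak link was the dormant share, a difference of readings. Putting the rule's south-west pool, 0.490, back in gave a dormant-to-starting-material ratio of 0.225, an estimate carrying the scatter of the readings; holding that ratio for the flask gave 0.131 starting material there.

The forecast gave starting material 13 %, mono adduct 24 %, other mono adduct 23 % and bis adduct 37 %, noting “The mono adducts split about evenly.”

The flask gave starting material 13.7 %, mono adduct 23.3 %, other mono adduct 22.5 % and bis adduct 37.1 %, amounts that read the same to the whole percent from 0.500 d to 50.0 d.

    starting material + coupling partner → mono adduct (k = 0.00738 M⁻¹ s⁻¹)
    starting material ⇌ dormant form (K = 0.250, k = 2.74 × 10⁻⁴ s⁻¹)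
    starting material + coupling partner → other mono adduct (k = 0.0101 M⁻¹ s⁻¹)
    coupling partner + other mono adduct → bis adduct (k = 0.0106 M⁻¹ s⁻¹)
    coupling partner + mono adduct → bis adduct (k = 0.00551 M⁻¹ s⁻¹)

Starting material and dormant form together held 17.1 % of the flask's charge, against a survivor fraction of 0.160. With the other charge and the time held, bis adduct in the flask moved by 5 points at a partner charge of 0.223 M or 0.256 M. For a neighbouring flask with 0.060 M of coupling partner, the survivor fraction came to 0.722, with mono adducts 0.255 and bis adduct 0.0225. That neighbour held 72.4 % as starting material and dormant form, and 25.3 % as mono adducts. Its bis adduct came to 2.37 %.

The data were generated by integration with constants of no real substance, noise included.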